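## Structural features

The target is a single bicyclic heteroaromatic, a benzene ring fused along the C3a–C7a bond to a pyrrole ring, with no side chain and no stereocentre, so no stereochemical relationship has to be controlled. It carries three bromines: two on the adjacent pyrrole carbons C2 and C3 and one on the benzene ring at C6, para to C3a and meta to the nitrogen-bearing C7a, while N1 stays unsubstituted. The 2,3-dibromo enamine unit of the N–H indole is the fragile part, since acid, light and moisture lead toward oxindoles, so it should be made last under cold, neutral and dry conditions. C3 and C2 are the innately nucleophilic positions of an indole and accept bromine directly. The real difficulty is the lone bromine at C6, which electrophilic bromination of an indole does not reach selectively, so it has to arrive together with the carbon skeleton. The key step exploits the fact that the four benzene carbons C4 to C7 can be laid onto a finished pyrrole: C4 and C7 are one-carbon appendages on pyrrole C3 and C2, tied together through a lactone as a pyranone diene. C5 and C6 come from a two-carbon alkyne that already carries the C6 bromine and, at C5, a silicon group that is removed afterwards.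

## Logic of the disconnections

19 back to 17. The C2–Br and C3–Br bonds are cut first, because these are the bonds an indole forms unaided through its enamine reactivity. This removes the sensitive dihalo unit and leaves a monobromo indole. The forward step must stop after two brominations on the pyrrole ring, which is why it is run last, cold and dry.

17 back to 15. The N1–H bond is traced back to an N1–CH2 bond of a pivaloyloxymethyl group. Nitrogen has to stay substituted through the pyranone chemistry, and the substituent must leave the nitrogen lone pair available to the diene. A silylethoxymethyl group was rejected: it would not survive the acid needed one step earlier, and removing it first with fluoride would expose an aryl silane ortho to bromine to conditions that can open an aryne pathway. The forward demand is a removal that leaves the aryl bromide alone, which ammonolysis of the pivalate meets.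

15 back to 14. The C5–H bond is traced back to C5–Si. The silicon turns the hazardous parent bromoalkyne into the stable, handleable 12 and biases the orientation of the cycloaddition. The forward step is an ipso-protonation at C5, which must outrun acid damage to the 2,3-unsubstituted indole; acid is preferred to anionic cleavage because of the neighbouring bromine.

14 back to 10 and 12. The bonds C4–C5 and C6–C7 are cut and a carbon dioxide bridge between C4 and C7 is put back. This dissolves the benzene ring into a pyrrole-fused pyranone and a two-carbon alkyne, makes the route convergent and places bromine at C6 without any substitution on an indole. The forward step needs heat, an excess of the weak dienophile, and regiocontrol so that the bromine-bearing carbon bonds to C7.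

10 back to 8. The lactone bond O6–C5 is cut and C4 is returned to a CH2 group, giving an open formyl acid in which all ring atoms of the pyranone are already present. The forward cyclodehydration must be anhydrous, and the C7-unsubstituted enol lactone must be used promptly.

8 back to 7, then to 5 and 6. The benzyl–oxygen bond of the ester and the N1–CH2 bond are cut. The carboxyl group has to be masked during formylation and N-alkylation, and it has to be unmasked without base because the pivalate on nitrogen is base-labile; hydrogenolysis of a benzyl ester meets both needs. The N-alkylation needs only carbonate because the formyl group acidifies the N–H.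

5 back to 3. The C2–CHO bond is cut. The forward formylation must choose C2 over C5; it is placed before N-alkylation so that C2, which lies between nitrogen and the side chain, is as uncrowded as possible.

3 back to 1 and 2. The ester O–CH2 bond is cut, which leads to two purchased compounds. The forward step must alkylate oxygen and not nitrogen, which a weak base ensures.

12 back to 11. The C(sp)–Br bond is cut, which leads to a purchased alkyne. The forward bromination must stop at the terminal C–H and leave the C–Si bond intact.

## Other disconnections considered

Alternative 1: The cut is C3–C3a of the pyrrole ring. 5-Bromo-2-iodoaniline A1 would be added to methyl propiolate A2 to give methyl (2Z)-3-[(5-bromo-2-iodophenyl)amino]prop-2-enoate A3. Zerovalent palladium formed from Pd(OAc)2 would insert into the C–I bond of A3 and the aryl group would couple to the enamine carbon, giving methyl 6-bromo-1H-indole-3-carboxylate A4. The ester of A4 holds C3 until hydrolysis and bromodecarboxylation, with C2 bromination, lead to 19.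
- In its favour: the C6 bromine is fixed by purchased A1, oxidative addition distinguishes C–I from C–Br, and about four operations should suffice.
- Against it: the catalyst must be kept from the C–Br bond, the C3 ester of A4 deactivates the pyrrole ring so that electrophiles tend toward the benzene ring, and the ester-for-bromine exchange needs an ipso attack on the derived acid.
- Comparison: on structure it closes the five-membered ring on a bought benzene, whereas the chosen plan builds the benzene ring. Its placement of bromine is certain while the chosen plan depends on the orientation of a cycloaddition, so the alternative is the better on that point. On mechanism it is an organometallic cyclisation against a metal-free pericyclic step, with no clear advantage either way. On step economy the alternative is clearly the better.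

Alternative 2: The cut is C5–C6. 3-Ethenyl-1-tosyl-1H-pyrrole-2-carbaldehyde A5 would be converted by dibromo-olefination into 2-(2,2-dibromoethenyl)-3-ethenyl-1-tosyl-1H-pyrrole A6. Thermal 6π-electrocyclisation of A6 through the pyrrole C2–C3 bond would give 6,6-dibromo-1-tosyl-5,6-dihydro-1H-indole A7, and loss of hydrogen bromide from A7 would give 6-bromo-1-tosyl-1H-indole A8.
- In its favour: like the chosen plan it grows the benzene ring on a pyrrole, the position of bromine is unambiguous because the dibromomethylene carbon of A6 becomes C6, and no silicon has to be removed.
- Against it: A5 needs several steps of its own, the ring closure borrows a double bond from the aromatic pyrrole and forces one bromine inward so that a high temperature is expected, geminal dibromoalkenes such as A6 are thermally delicate, and the sulfonyl group of A8 must be removed afterwards.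
- Comparison: on structure both plans make the same ring, and the alternative is the better on regiochemical certainty. On mechanism both are pericyclic steps followed by loss of a small molecule; the chosen cycloaddition is intermolecular and convergent, whereas the electrocyclisation needs a fully assembled triene. On step economy the two are about equal, the alternative saving the desilylation but spending more steps before its key step.

Alternative 3: The cut is N1–C7a. 4-Bromobenzaldehyde A9 would be condensed with ethyl azidoacetate A10 to give ethyl (2Z)-2-azido-3-(4-bromophenyl)prop-2-enoate A11. Thermolysis of A11 would expel dinitrogen, and the vinyl nitrene would insert into an ortho C–H bond to give ethyl 6-bromo-1H-indole-2-carboxylate A12. The ester of A12 holds C2 until C3 bromination, hydrolysis and decarboxylative bromination lead to 19.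
- In its favour: there are two steps from cheap A9 to the indole A12, the two ortho positions of A11 are equivalent so a single isomer should form, and bromine is certain to sit at C6.
- Against it: the organic azide A11 is heated to release gas, the condensation of A9 with A10 is usually the weak step, and replacing a C2 carboxyl by bromine is harder than at C3.
- Comparison: on structure it again closes the pyrrole ring on a bought benzene and is the better on regiochemical certainty. On mechanism a nitrene insertion replaces a cycloaddition, and the chosen plan is the better on process safety. On step economy the alternative is the better by several steps, although its placeholder exchange is less mild than a protodesilylation.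

Key step: step 7

Remark on structure: in 10 the terminus C7 is bonded to C7a and to the ring oxygen O6; nitrogen sits on C7a, so it acts on C7 as the donor of an enamine, not as a direct neighbour. C4 is the former CH2, C5 the former carboxyl carbon and C7 the former formyl carbon.

Remark on the chemistry: the pivaloyloxymethyl group on nitrogen is assumed to tolerate trifluoroacetic acid in dichloromethane at room temperature, as pivalate esters and N-acyloxymethyl azoles normally do.

## Route

Step 1
Reactants: 1 2-(1H-pyrrol-3-yl)acetic acid; 2 benzyl bromide
Product: 3 benzyl 2-(1H-pyrrol-3-yl)acetate
Conditions: KHCO3, DMF, rt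
Reagents that add atoms: none
Why: SN2 O-alkylation of the carboxylate; bicarbonate is too weak to deprotonate the pyrrole N–H, so only the ester should form, and benzyl is chosen because it can later be removed by hydrogenolysis without base.

Step 2
Reactants: 3 benzyl 2-(1H-pyrrol-3-yl)acetate
Product: 5 benzyl 2-(2-formyl-1H-pyrrol-3-yl)acetate, via iminium chloride 4 (not isolated)
Conditions: POCl3, DMF, CH2Cl2, 0 °C to rt; then aq. NaOAc
Reagents that add atoms: N,N-dimethylformamide, CN(C)C=O (formyl carbon); water, O (formyl oxygen)
Why: Vilsmeier–Haack formylation of the free N–H pyrrole; attack at C2, the α-position whose σ-complex is stabilised by the adjacent C3 side chain, should be preferred over C5, and leaving nitrogen unsubstituted keeps C2 uncrowded. Aqueous acetate hydrolyses iminium salt 4; any C5-formyl isomer is removed by chromatography and could not lactonise later in any case.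

Step 3
Reactants: 5 benzyl 2-(2-formyl-1H-pyrrol-3-yl)acetate; 6 chloromethyl pivalate
Product: 7 benzyl 2-{2-formyl-1-[(pivaloyloxy)methyl]-1H-pyrrol-3-yl}acetate
Conditions: K2CO3, DMF, 0 °C to rt
Reagents that add atoms: none
Why: The N–H of a 2-formylpyrrole is acidic enough for carbonate, and the pyrrolide is alkylated at nitrogen by the chloromethyl ester (SN2). The N-acyloxymethyl group leaves the nitrogen lone pair available to the later diene, tolerates acid and heat, and is removable by ammonolysis.

Step 4
Reactants: 7 benzyl 2-{2-formyl-1-[(pivaloyloxy)methyl]-1H-pyrrol-3-yl}acetate
Product: 8 2-{2-formyl-1-[(pivaloyloxy)methyl]-1H-pyrrol-3-yl}acetic acid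
Conditions: H2 (1 atm), 10% Pd/C, EtOAc, rt
Reagents that add atoms: none
Why: Catalytic hydrogenolysis of the benzyl ester under neutral conditions; the pyrrole-2-carbaldehyde (a vinylogous formamide) and the pivalate N,O-acetal should not be reduced at 1 atm, and no base that could cleave the pivalate is involved.

Step 5
Reactants: 8 2-{2-formyl-1-[(pivaloyloxy)methyl]-1H-pyrrol-3-yl}acetic acid
Product: 10 1-[(pivaloyloxy)methyl]pyrano[3,4-b]pyrrol-5(1H)-one, via mixed acetic anhydride 9 (not isolated)
Conditions: Ac2O, 90 °C; evaporate, use promptly
Reagents that add atoms: none
Why: Cyclodehydration of an ortho-formyl heteroarylacetic acid: mixed anhydride 9 acylates the formyl oxygen (equivalently, the derived ketene undergoes 6π-oxa-electrocyclisation) and loss of the C4 proton gives the enol lactone, the standard entry to pyrano-fused pyrrolones and indolones. Push–pull conjugation from N1 to the C5 carbonyl should make this masked pyrrole-2,3-quinodimethane isolable.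

Step 6
Reactants: 11 trimethylsilylacetylene
Product: 12 (bromoethynyl)trimethylsilane
Conditions: NBS (1.05 equiv), AgNO3 (10 mol %), acetone, rt, dark
Reagents that add atoms: N-bromosuccinimide, O=C1CCC(=O)N1Br
Why: AgNO3-catalysed electrophilic bromination of the terminal alkyne through the alkynyl intermediate Me3SiC≡CAg, a standard preparation of 1-bromoalkynes. Only about one equivalent of NBS is used so that the C–Si bond is not attacked, and the volatile product is used fresh.

Step 7
Reactants: 10 1-[(pivaloyloxy)methyl]pyrano[3,4-b]pyrrol-5(1H)-one; 12 (bromoethynyl)trimethylsilane
Product: 14 [6-bromo-5-(trimethylsilyl)-1H-indol-1-yl]methyl pivalate, via bridged lactone cycloadduct 13 (not isolated)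
Conditions: 12 (5 equiv), PhCl, 140 °C, sealed tube
Reagents that add atoms: none
Why: Thermal normal-demand [4+2] cycloaddition of the pyranone diene C7=C7a–C3a=C4 to the alkyne gives the carbon dioxide-bridged lactone 13, in which the pyrrole sextet is restored, and retro-[4+2] loss of carbon dioxide then leaves the benzene ring. The closest known reaction is the alkyne Diels–Alder/decarboxylation of pyrano[3,4-b]pyrrol-5(1H)-ones and pyrano[3,4-b]indol-3-ones to indoles and carbazoles, a branch of 2-pyranone benzannulation. The one new ring (C3a–C4–C5–C6–C7–C7a) is closed by intermolecular suprafacial cycloaddition that forms C4–C5 and C6–C7 together and is aromatised by cycloreversion; the sp3 bridgeheads C4 and C7 of 13 are transient (racemic, relative configuration fixed by the bridge) and no stereocentre remains in 14. The selectivity needed is regiochemical: C7, which bears O6 and is the β-carbon of the enamine N1–C7a=C7, should be the more nucleophilic diene terminus, while the carbonyl on the C4 side lowers the coefficient there. In the alkyne the silyl group stabilises negative charge building on its own carbon, so the leading bond should form between C7 and the bromine-bearing carbon, placing bromine at C6 and silicon at C5. Steric steering points the same way but is slight, since the bulky silyl group merely avoids the side of C7 that lies peri to the N-substituent. The low dienophilicity is offset by excess alkyne and by the driving force of regaining two aromatic rings, and the acyloxymethyl group is thermally inert.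

Step 8
Reactants: 14 [6-bromo-5-(trimethylsilyl)-1H-indol-1-yl]methyl pivalate
Product: 15 (6-bromo-1H-indol-1-yl)methyl pivalate
Conditions: CF3CO2H, CH2Cl2 (1:3), 0.02 M, 0 °C to rt
Reagents that add atoms: none
Why: Electrophilic ipso-protodesilylation: protonation at C5, which is para to the nitrogen-bearing C7a, gives a β-silyl-stabilised arenium ion that loses silicon to trifluoroacetate. The pivalate N,O-acetal and the aryl bromide should tolerate the acid, and removing silicon by acid before any base or fluoride is used avoids an aryl anion ortho to bromine.

Step 9
Reactants: 15 (6-bromo-1H-indol-1-yl)methyl pivalate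
Product: 17 6-bromo-1H-indole, via N-hydroxymethyl indole 16 (not isolated)
Conditions: NH3 (7 M in MeOH), rt
Reagents that add atoms: none
Why: Ammonolysis of the pivalate gives the N-hydroxymethyl indole 16, which releases formaldehyde (taken up by ammonia) to leave the N–H indole. This is the established way of removing N-pivaloyloxymethyl groups from pyrroles and indoles, and it leaves the aryl bromide untouched.

Step 10
Reactants: 17 6-bromo-1H-indole
Product: 19 2,3,6-tribromo-1H-indole, via 3,6-dibromo-1H-indole 18 (not isolated)
Conditions: NBS (2.05 equiv), THF, −78 °C to 0 °C, dark, anhydrous
Reagents that add atoms: N-bromosuccinimide, O=C1CCC(=O)N1Br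
Why: Electrophilic bromination of the indole enamine: the first equivalent reacts at C3 to give 18, the second brominates C2 (directly, or by C3 attack followed by a 1,2-bromine shift and proton loss). At low temperature the benzene ring, deactivated by the C6 bromine, should not compete, and dry, cold, dark conditions protect the labile 2,3-dibromoindole from hydrolysis to oxindoles.

## Compound list

1 | 2-(1H-pyrrol-3-yl)acetic acid | OC(=O)Cc1cc[nH]c1 | starting material
2 | benzyl bromide | BrCc1ccccc1 | starting material
3 | benzyl 2-(1H-pyrrol-3-yl)acetate | O=C(Cc1cc[nH]c1)OCc1ccccc1 | intermediate
4 | N-({3-[2-(benzyloxy)-2-oxoethyl]-1H-pyrrol-2-yl}methylidene)-N-methylmethanaminium chloride, not isolated | C[N+](C)=Cc1[nH]ccc1CC(=O)OCc1ccccc1.[Cl-] | intermediate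
5 | benzyl 2-(2-formyl-1H-pyrrol-3-yl)acetate | O=Cc1[nH]ccc1CC(=O)OCc1ccccc1 | intermediate
6 | chloromethyl pivalate | CC(C)(C)C(=O)OCCl | starting material
7 | benzyl 2-{2-formyl-1-[(pivaloyloxy)methyl]-1H-pyrrol-3-yl}acetate | O=Cc1n(COC(=O)C(C)(C)C)ccc1CC(=O)OCc1ccccc1 | intermediate
8 | 2-{2-formyl-1-[(pivaloyloxy)methyl]-1H-pyrrol-3-yl}acetic acid | O=Cc1n(COC(=O)C(C)(C)C)ccc1CC(=O)O | intermediate
9 | acetic 2-{2-formyl-1-[(pivaloyloxy)methyl]-1H-pyrrol-3-yl}acetic anhydride, not isolated | O=Cc1n(COC(=O)C(C)(C)C)ccc1CC(=O)OC(C)=O | intermediate
10 | 1-[(pivaloyloxy)methyl]pyrano[3,4-b]pyrrol-5(1H)-one | O=C1C=C2C=CN(COC(=O)C(C)(C)C)C2=CO1 | intermediate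
11 | trimethylsilylacetylene | C#C[Si](C)(C)C | starting material
12 | (bromoethynyl)trimethylsilane | C[Si](C)(C)C#CBr | intermediate
13 | bridged lactone cycloadduct, not isolated: indole skeleton with sp3 C4 and C7 joined by a –C(=O)–O– bridge (carbonyl on C4, oxygen on C7), C5=C6 bearing SiMe3 at C5 and Br at C6, N-pivaloyloxymethyl; racemic, one enantiomer drawn | O=C1O[C@H]2C(Br)=C([Si](C)(C)C)[C@@H]1c1ccn(COC(=O)C(C)(C)C)c12 | intermediate
14 | [6-bromo-5-(trimethylsilyl)-1H-indol-1-yl]methyl pivalate | CC(C)(C)C(=O)OCn1ccc2cc([Si](C)(C)C)c(Br)cc21 | intermediate
15 | (6-bromo-1H-indol-1-yl)methyl pivalate | CC(C)(C)C(=O)OCn1ccc2ccc(Br)cc21 | intermediate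
16 | (6-bromo-1H-indol-1-yl)methanol, not isolated | OCn1ccc2ccc(Br)cc21 | intermediate
17 | 6-bromo-1H-indole | Brc1ccc2cc[nH]c2c1 | intermediate
18 | 3,6-dibromo-1H-indole, not isolated | Brc1ccc2c(Br)c[nH]c2c1 | intermediate
19 | 2,3,6-tribromo-1H-indole | Brc1ccc2c(Br)c(Br)[nH]c2c1 | target

## Step count and least certain steps

Total step count: 10. Longest linear sequence: 9 (steps 1 to 5 and 7 to 10); step 6 is a one-step side branch.

Step 7 (key step). The bromo silyl alkyne is a weak dienophile, so thermal self-reaction or decomposition of the pyranone may outrun cycloaddition. The electronic bias of the alkyne may also be too small, so that bond formation in the reversed orientation competes and bromine ends up at C5. The fallback keeps the disconnection but uses a strongly polarised dienophile and a different traceless group; it sets out from 10 and comes back to the route at 17. Purchased ethyl prop-2-ynoate F1 is brominated with NBS and catalytic AgNO3 to give ethyl 3-bromoprop-2-ynoate F2, which carries bromine on the electrophilic β-carbon of an ynoate; that carbon should bond to the nucleophilic C7 of 10 at a lower temperature. The resulting bridged lactone cycloadduct F3 loses carbon dioxide to give ethyl 6-bromo-1-[(pivaloyloxy)methyl]-1H-indole-5-carboxylate F4. LiOH in aqueous THF/MeOH cleaves both the ethyl ester and the N-substituent to give 6-bromo-1H-indole-5-carboxylic acid F5. Protodecarboxylation catalysed by Ag2CO3 (AcOH, DMSO, 120 °C), which is favoured by the ortho halogen, returns the route at 17.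

Step 8. Ipso-protonation at C5 is slowed by the ortho bromine, so acid-induced self-condensation of the 2,3-unsubstituted indole (C3 protonation and capture of the indoleninium ion by a second molecule) or ionisation of the N–CH2–O acetal may compete. The fallback changes the polarity of the desilylation; it sets out from 14 and comes back at 17. KOH in DMSO/water (6:1) at about 75 °C should cleave the aryl–silicon bond by nucleophilic attack at silicon, which the ortho bromine accelerates; the water-rich medium is chosen so that proton transfer accompanies Si–C cleavage and outruns loss of bromide. The same base hydrolyses the pivalate and releases formaldehyde, so no new compound arises on this path, hence the entry F0.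

Step 5. The C7-unsubstituted enol lactone may dimerise by self-cycloaddition or ring-open on concentration and chromatography, so material is lost between formation and use. The fallback avoids isolation; it sets out from 8 and comes back at 14. The acid is heated with Ac2O in chlorobenzene at 130–140 °C in the presence of excess 12, so that 10 is intercepted as it forms, in the manner used for transient benzopyranones. No new compound arises on this path, hence the entry F0.

Step 2. Attack of the chloroiminium ion at C5, the unhindered α-position, may compete with attack at C2, so that the needed isomer is obtained only after a wasteful separation. The fallback fixes the substitution pattern by cross-coupling; it sets out from 6 and comes back at 8. Purchased 3-bromo-1H-pyrrole-2-carbaldehyde F6 is N-alkylated with 6 (K2CO3, DMF) to give (3-bromo-2-formyl-1H-pyrrol-1-yl)methyl pivalate F7. Because a zinc ester enolate would add to a free aldehyde, the formyl group is masked with ethane-1,2-diol (cat. p-TsOH, toluene, Dean–Stark) as [3-bromo-2-(1,3-dioxolan-2-yl)-1H-pyrrol-1-yl]methyl pivalate F8. Coupling of F8 with the Reformatsky reagent bromo(2-tert-butoxy-2-oxoethyl)zinc F9 under Pd2(dba)3/XPhos in THF gives tert-butyl 2-{2-(1,3-dioxolan-2-yl)-1-[(pivaloyloxy)methyl]-1H-pyrrol-3-yl}acetate F10. Trifluoroacetic acid in wet dichloromethane then cleaves the tert-butyl ester and the dioxolane together, and the route is rejoined at 8.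

Step 10. The N–H 3-bromo intermediate may decompose before the second bromination, 3-bromoindolenine species may be captured by adventitious water to give oxindoles, or bromination may continue onto the benzene ring. The fallback brominates before deprotection; it sets out from 15 and comes back at 19. NBS (2 equiv) in THF should give (2,3,6-tribromo-1H-indol-1-yl)methyl pivalate F11 through N-substituted bromoindoles that are stable to handling. Ammonolysis (NH3 in MeOH, rt) then removes the N-substituent with C3 already blocked against formaldehyde.

## Further compounds

F1 | step 7 | ethyl prop-2-ynoate | C#CC(=O)OCC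
F2 | step 7 | ethyl 3-bromoprop-2-ynoate | CCOC(=O)C#CBr
F3 | step 7 | bridged lactone cycloadduct of 10 and F2 (carbonyl on C4, oxygen on C7, ester at C5, Br at C6; racemic, one enantiomer drawn) | O=C1O[C@H]2C(Br)=C(C(=O)OCC)[C@@H]1c1ccn(COC(=O)C(C)(C)C)c12
F4 | step 7 | ethyl 6-bromo-1-[(pivaloyloxy)methyl]-1H-indole-5-carboxylate | CCOC(=O)c1cc2ccn(COC(=O)C(C)(C)C)c2cc1Br
F5 | step 7 | 6-bromo-1H-indole-5-carboxylic acid | OC(=O)c1cc2cc[nH]c2cc1Br
F0 | step 8 | none | none
F0 | step 5 | none | none
F6 | step 2 | 3-bromo-1H-pyrrole-2-carbaldehyde | O=Cc1[nH]ccc1Br
F7 | step 2 | (3-bromo-2-formyl-1H-pyrrol-1-yl)methyl pivalate | O=Cc1n(COC(=O)C(C)(C)C)ccc1Br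
F8 | step 2 | [3-bromo-2-(1,3-dioxolan-2-yl)-1H-pyrrol-1-yl]methyl pivalate | CC(C)(C)C(=O)OCn1ccc(Br)c1C1OCCO1
F9 | step 2 | bromo(2-tert-butoxy-2-oxoethyl)zinc | CC(C)(C)OC(=O)C[Zn]Br
F10 | step 2 | tert-butyl 2-{2-(1,3-dioxolan-2-yl)-1-[(pivaloyloxy)methyl]-1H-pyrrol-3-yl}acetate | CC(C)(C)OC(=O)Cc1ccn(COC(=O)C(C)(C)C)c1C1OCCO1
F11 | step 10 | (2,3,6-tribromo-1H-indol-1-yl)methyl pivalate | CC(C)(C)C(=O)OCn1c(Br)c(Br)c2ccc(Br)cc21
A1 | alternative 1 | 5-bromo-2-iodoaniline | Nc1cc(Br)ccc1I
A2 | alternative 1 | methyl propiolate | C#CC(=O)OC
A3 | alternative 1 | methyl (2Z)-3-[(5-bromo-2-iodophenyl)amino]prop-2-enoate | COC(=O)/C=C\Nc1cc(Br)ccc1I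
A4 | alternative 1 | methyl 6-bromo-1H-indole-3-carboxylate | COC(=O)c1c[nH]c2cc(Br)ccc12
A5 | alternative 2 | 3-ethenyl-1-tosyl-1H-pyrrole-2-carbaldehyde | Cc1ccc(cc1)S(=O)(=O)n1ccc(C=C)c1C=O
A6 | alternative 2 | 2-(2,2-dibromoethenyl)-3-ethenyl-1-tosyl-1H-pyrrole | Cc1ccc(cc1)S(=O)(=O)n1ccc(C=C)c1C=C(Br)Br
A7 | alternative 2 | 6,6-dibromo-1-tosyl-5,6-dihydro-1H-indole | Cc1ccc(cc1)S(=O)(=O)N1C=CC2=CCC(Br)(Br)C=C12
A8 | alternative 2 | 6-bromo-1-tosyl-1H-indole | Cc1ccc(cc1)S(=O)(=O)n1ccc2ccc(Br)cc21
A9 | alternative 3 | 4-bromobenzaldehyde | O=Cc1ccc(Br)cc1
A10 | alternative 3 | ethyl azidoacetate | CCOC(=O)CN=[N+]=[N-]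
A11 | alternative 3 | ethyl (2Z)-2-azido-3-(4-bromophenyl)prop-2-enoate | CCOC(=O)/C(N=[N+]=[N-])=C/c1ccc(Br)cc1
A12 | alternative 3 | ethyl 6-bromo-1H-indole-2-carboxylate | CCOC(=O)c1cc2ccc(Br)cc2[nH]1
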